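## Structural features

The target is a 2-arylbenzofuran: benzene ring A is fused along the C3a–C7a edge to furan ring C, whose C2 carries ring B (a 2-hydroxy-4-methoxyphenyl group) and whose C3 carries a methoxy group. Ring A bears a free hydroxyl at C6 and a 3-methylbut-2-enyl (prenyl) chain at C5, ortho to one another, while C4 and C7 are unsubstituted. There is no stereocentre and no stereogenic double bond, so no stereocentres stand next to each other and the whole problem is one of regiochemistry and functional-group tolerance. The fragile elements are the prenyl alkene beside a phenol (acid closes it to a chroman, hydrogenation saturates it), the electron-rich enol-ether-like C2=C3 bond of the 3-methoxybenzofuran, and the two free phenols, which oxidise readily under base and air. The real difficulty is to put carbon on C5 and oxygen on C6 of ring A without positional isomers, while keeping four oxygens differentiated as two methyl ethers and two free hydroxyls. The key step uses the fact that the C5-prenyl/C6-oxygen pair is exactly the substituent pair of a siloxyalkyne R–C≡C–OSi. Ring A can therefore be grown onto the C3a–C7a edge of a furan that already carries ring B on the future C2 and the methoxy group on the future C3.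

## Logic of the disconnections

**22 ⇒ 21 (two O–Si bonds, at O6 and O2′).** Both phenols are masked as bulky silyl ethers because a free O2′–H would add to the ketene of the key step and would be sulfonylated and then reduced away in the deoxygenation. Silicon is chosen because fluoride is the one deprotection that touches neither the ortho-prenyl phenol nor the 3-methoxybenzofuran. The gain is a non-acidic, non-reductive last step; the demand is that both silyl groups survive everything before it, which is why O2′ carries the same triisopropylsilyl group as O6 rather than a smaller one.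

**21 ⇒ 20 ⇒ 19 (C4–H traced back to C4–O).** An oxygen is added retrosynthetically at C4, because the annulation leaves a hydroxyl on the carbon that comes from the ketene carbonyl. This exposes the retron of the benzannulation at the cost of two forward steps. The forward removal must work at a carbon flanked by C5 (prenyl) and the ring fusion C3a, and must not hydrogenate the prenyl alkene, hence sulfonate activation and homogeneous formate reduction rather than hydrogenolysis.

**19 ⇒ 10 + 14 (C3a–C4, C4–C5 and C6–C7).** Cutting these three bonds removes ring A and leaves a furan carrying ring B and the methoxy group, plus a two-carbon alkyne that brings C5 with prenyl and C6 with oxygen. The cut is made here because the polarity of 14 fixes the prenyl/oxygen adjacency and because only one furan carbon can take part in ring closure. The forward step needs a ketene on the furan α-carbon, no nucleophilic O–H anywhere in 10, and irradiation that spares the product.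

**10 ⇒ 8 (the C=N2 bond at the methyl carbon).** The diazo group is traced to a methyl ketone by diazo transfer instead of to an acid chloride and the parent diazoalkane, which removes the most hazardous reagent of the sequence. The demand is a single enolisable position, which 8 provides, and conditions mild enough for the aryl silyl ether.

**8 ⇒ 6 (bond between the furan α-carbon, the future C7a, and the acetyl carbon).** The acetyl group is put on by metalation of the only remaining furan α-position. This avoids carrying a carboxyl group through several redox-neutral manipulations; the demand is that this C–H be deprotonated in preference to the aryl C–H between the two ring B oxygens.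

**6 ⇒ 3 + 2, and 2 ⇒ 1 (the aryl–furan bond, future C2–C1′; one O–Si bond).** The furan is taken with its methoxy group already in place, which then directs metalation to the adjacent α-carbon. A copper-mediated methoxylation of a β-bromofuran lying next to an ortho-oxygenated aryl ring is thereby avoided; hot methoxide would strip an aryl silyl ether there and the freed phenoxide could close onto the bromide. The gain is two catalogue building blocks joined in one operation; the demand is a cross-coupling that tolerates an electron-rich, ortho-substituted bromide.

**14 ⇒ 11 (one alkyne carbon and the O–Si bond).** The siloxyalkyne is traced to an ester by one-carbon homologation through an ynolate: the ester carbonyl carbon becomes the oxygen-bearing alkyne carbon (future C6) and the added carbon becomes the prenyl-bearing one (future C5). The demand is carbonyl addition in preference to deprotonation of the doubly activated methylene group of 11, and silylation on oxygen rather than on carbon.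

## Other disconnections considered

**Alternative 1:** The cut is the O1–C2 bond of the furan ring, after ring B has been removed at C2–C1′.
- Forward key step: aqueous base opens the lactone of the bromocoumarin A2 (3-bromo-4-methoxy-7-(methoxymethoxy)-6-prenylchromen-2-one), and the freed phenoxide displaces the vinylic bromide, contracting the pyranone to the benzofuran-2-carboxylic acid A1 (Perkin rearrangement). Ring B would follow by decarboxylative arylation of A1 with bromide 2, then removal of the acetal and silyl groups.
- In favour: ionic chemistry without light or diazo compounds; ring A never carries a superfluous oxygen, so no deoxygenation is needed, and on that point it is better than the chosen plan. Late, convergent arrival of ring B is the equal of the chosen plan.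
- Against: the 4-methoxy group makes A2 a vinylogous carbonate, so base may attack C4 and expel methoxide. After ring opening the same group donates into the acrylate and should slow substitution at the bromide-bearing carbon, relative to the unsubstituted cases on which the rearrangement rests. The methoxymethyl ether needs acid for removal, the reagent class an ortho-prenyl phenol tolerates least.
- Comparison, structure: the key step makes only the furan ring; the prenyl/oxygen pattern of ring A and the C2–aryl bond are left to other steps, whereas the chosen key step sets that pattern itself.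
- Comparison, mechanism: simpler, but with the specific doubt above, against a pericyclic cascade whose regiochemistry is dictated by alkyne polarity.
- Comparison, step economy: it saves the two deoxygenation steps but needs coumarin assembly, O-methylation, bromination, regioselective prenylation, protection, the coupling and two different deprotections, and is estimated to be longer than nine steps.

**Alternative 2:** The cut is the C2=C3 double bond of the furan.
- Forward key step: a tertiary amine converts the α-methoxybenzylphosphonium salt A4 into its ylide, which olefinates the neighbouring aryl ester carbonyl (intramolecular Wittig reaction) and closes the furan, giving the bis-silyl ether A3.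
- In favour: rings A and B are joined by a simple esterification and the furan closes with both C2 and C3 substituents in place. There is no light, no diazo compound and no superfluous oxygen, and A3 is one fluoride step from the target; that endgame is better than the three-step endgame of the chosen plan.
- Against: ester olefination of this kind is established for benzylic ylides without an α-heteroatom. The α-methoxy group makes A4 an O,P-acetal that can ionise, so preparing it beside a phenolic ester and two aryl silyl ethers is delicate, and acyl transfer from oxygen to the ylide carbon can divert the reaction. The prenyl/oxygen pattern of ring A still has to be built separately.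
- Comparison, structure: A3 is closer to the target than 19 is.
- Comparison, mechanism: the chosen annulation is better precedented for its substrate class.
- Comparison, step economy: the shorter endgame is offset by the steps needed to build the formylated, prenylated, differentially protected ring A piece; overall comparable, with the risk concentrated in making A4.

**Alternative 3:** The cut is the three ring B bonds C1′–C2′, C2′–C3′ and C4′–C5′.
- Forward key step: photochemical Wolff rearrangement of the dienyl diazo ketone A6 gives a vinylketene that combines with methoxyethyne A7 by [2+2] cycloaddition, 4π opening and 6π closure, giving A5 with ring B as the free phenol.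
- In favour: it is the same reaction family, and α,β-unsaturated diazo ketones are its classical substrates, so the mechanistic precedent is at least equal. The hydroxyl the annulation creates is the one the target needs at C2′, so nothing has to be removed and A5 is one desilylation from the target; here it is better than the chosen plan.
- Against: ring B is the easy part of the molecule (it is bought as 1 in the chosen plan), while the difficult ring A pattern must be solved beforehand by other means. A6 requires a complete prenylated 3-methoxybenzofuran, chain extension at C2 and a diazo transfer. A7 is a low-boiling, unstable alkyne that must be prepared and handled cold, a safety and handling penalty relative to 14. The extended enone chromophore of A6 invites E/Z isomerisation and pyrazole formation in competition with the Wolff rearrangement.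
- Comparison, structure: the annulation is spent where it is least needed.
- Comparison, mechanism: equal.
- Comparison, step economy: shorter after the key step, clearly longer before it, and longer overall.

Key step: step 6

Assumption: 3-methoxyfuran (3) is taken as a catalogue compound (otherwise one copper-mediated methoxylation from 3-bromofuran); the target is achiral and every stereogenic in-flask intermediate is racemic.

## Route

Step 1
Reactants: 1 2-bromo-5-methoxyphenol
Product: 2 (2-bromo-5-methoxyphenoxy)triisopropylsilane
Conditions: TIPSCl, imidazole, DMF, rt
Reagents that add atoms: chlorotriisopropylsilane, CC(C)[Si](Cl)(C(C)C)C(C)C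
Why: Imidazole-promoted O-silylation of a phenol; the triisopropylsilyl ether is chosen because it must withstand organolithium reagents, LiN(SiMe3)2, aqueous triethylamine and the triflation base, and is later removed by fluoride together with the O6 silyl group.

Step 2
Reactants: 3 3-methoxyfuran; 2 (2-bromo-5-methoxyphenoxy)triisopropylsilane
Product: 6 triisopropyl[5-methoxy-2-(3-methoxyfuran-2-yl)phenoxy]silane, via 2-lithio-3-methoxyfuran 4 (not isolated), via furylzinc chloride 5 (not isolated)
Conditions: 3, n-BuLi, THF, −78 → 0 °C; ZnCl2, 0 °C → rt; then 2, Pd(OAc)2 (cat.), SPhos, THF, 55 °C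
Reagents that add atoms: none
Why: Alkoxy-directed α-lithiation at the furan carbon flanked by ring oxygen and methoxy group, transmetalation to zinc and Negishi coupling; the biarylphosphine-ligated zerovalent palladium formed in situ is suited to an electron-rich, ortho-substituted aryl bromide.

Step 3
Reactants: 6 triisopropyl[5-methoxy-2-(3-methoxyfuran-2-yl)phenoxy]silane
Product: 8 1-{4-methoxy-5-[4-methoxy-2-(triisopropylsilyloxy)phenyl]furan-2-yl}ethanone, via 5-lithiofuran 7 (not isolated)
Conditions: n-BuLi, THF, −78 → −20 °C; MeC(O)N(OMe)Me, −78 → 0 °C; aq. NH4Cl
Reagents that add atoms: N-methoxy-N-methylacetamide, CC(=O)N(C)OC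
Why: The one remaining furan α-hydrogen is the most acidic C–H of 6, and the furyllithium adds only once to the N-methoxy-N-methylamide because the chelated tetrahedral adduct persists until work-up (Weinreb ketone synthesis).

Step 4
Reactants: 8 1-{4-methoxy-5-[4-methoxy-2-(triisopropylsilyloxy)phenyl]furan-2-yl}ethanone
Product: 10 2-diazo-1-{4-methoxy-5-[4-methoxy-2-(triisopropylsilyloxy)phenyl]furan-2-yl}ethanone, via trifluoroacetyl diketone 9 (not isolated)
Conditions: LiN(SiMe3)2, THF, −78 °C; CF3CO2CH2CF3; then 4-acetamidobenzenesulfonyl azide, Et3N, H2O (1 equiv), MeCN, rt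
Reagents that add atoms: 4-acetamidobenzenesulfonyl azide, CC(=O)Nc1ccc(cc1)S(=O)(=O)N=[N+]=[N-]
Why: Detrifluoroacetylative diazo transfer: Claisen trifluoroacetylation of the methyl ketone enolate activates the methyl group, and the sulfonyl azide then delivers N2 with loss of the trifluoroacetyl group as an N-acylsulfonamide; diazomethane is avoided and the aryl silyl ether sees no nucleophilic base.

Step 5
Reactants: 11 ethyl 4-methylpent-3-enoate
Product: 14 triisopropyl(5-methylhex-4-en-1-ynyloxy)silane, via lithium dibromoenolate 12 (not isolated), via lithium ynolate 13 (not isolated)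
Conditions: CH2Br2, lithium 2,2,6,6-tetramethylpiperidide, THF, −78 °C; 11; LiN(SiMe3)2; n-BuLi, −78 °C → rt; then TIPSCl, −78 °C → rt
Reagents that add atoms: dibromomethane, BrCBr; chlorotriisopropylsilane, CC(C)[Si](Cl)(C(C)C)C(C)C
Why: Kowalski ester homologation: acylation of dibromomethyllithium gives the dibromo ketone enolate, bromine–lithium exchange triggers a 1,2-shift of the prenyl methylene carbon to the carbenoid carbon to give the ynolate, and the bulky silyl chloride traps it on oxygen.

Step 6
Reactants: 10 2-diazo-1-{4-methoxy-5-[4-methoxy-2-(triisopropylsilyloxy)phenyl]furan-2-yl}ethanone; 14 triisopropyl(5-methylhex-4-en-1-ynyloxy)silane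
Product: 19 3-methoxy-2-[4-methoxy-2-(triisopropylsilyloxy)phenyl]-5-(3-methylbut-2-enyl)-6-(triisopropylsilyloxy)-1-benzofuran-4-ol, via furylketene 15 (not isolated), via siloxycyclobutenone 16 (not isolated), via dienylketene 17 (not isolated), via cyclohexadienone tautomer 18 (not isolated)
Conditions: 14 (1.3 equiv), hν (borosilicate-filtered Hg lamp or 450 nm LEDs), degassed ClCH2CH2Cl, rt; then 80 °C, dark
Reagents that add atoms: none
Why: Light expels N2 from 10 and the furyl group shifts to the former diazo carbon (Wolff rearrangement), giving ketene 15. The siloxyalkyne then undergoes a regiospecific [2+2] cycloaddition, its nucleophilic prenyl-bearing carbon attacking the ketene carbonyl carbon (C4–C5) while its oxygen-bearing carbon bonds to the former diazo carbon (C6–C7), giving 16. Reversible conrotatory 4π opening of 16 gives dienylketene 17, and only the isomer with the furyl group cis to the ketene-bearing carbon can react further. Ring A closes by thermal disrotatory 6π electrocyclisation of the ketene carbon onto the furan β-carbon (C3a–C4), a six-membered carbocyclic closure, and 18 tautomerises to the phenol with recovery of furan aromaticity. The closest known reaction type is the second-generation Danheiser benzannulation of heteroaryl diazo ketones with siloxyalkynes. No stereocentre is created. The selectivities needed are the [2+2] regiochemistry, secured by the polarisation of the O-silyl ynol ether; the site of closure, secured because the ketene-bearing furan carbon has only one carbon neighbour; and preference of the ketene for the alkyne over the prenyl alkene and oxygen nucleophiles, secured by the high nucleophilicity of 14 and by silylation of O2′. Heating after irradiation completes conversion of any remaining 16.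

Step 7
Reactants: 19 3-methoxy-2-[4-methoxy-2-(triisopropylsilyloxy)phenyl]-5-(3-methylbut-2-enyl)-6-(triisopropylsilyloxy)-1-benzofuran-4-ol
Product: 20 3-methoxy-2-[4-methoxy-2-(triisopropylsilyloxy)phenyl]-5-(3-methylbut-2-enyl)-6-(triisopropylsilyloxy)-1-benzofuran-4-yl trifluoromethanesulfonate
Conditions: Tf2O, pyridine, CH2Cl2, −20 → 0 °C
Reagents that add atoms: trifluoromethanesulfonic anhydride, O=S(=O)(OS(=O)(=O)C(F)(F)F)C(F)(F)F
Why: O-sulfonylation of the only free hydroxyl with the most reactive triflating agent, needed because this phenol is flanked by the prenyl group and the ring fusion; pyridine keeps the medium non-acidic so the prenyl alkene and silyl ethers are not touched.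

Step 8
Reactants: 20 3-methoxy-2-[4-methoxy-2-(triisopropylsilyloxy)phenyl]-5-(3-methylbut-2-enyl)-6-(triisopropylsilyloxy)-1-benzofuran-4-yl trifluoromethanesulfonate
Product: 21 triisopropyl{5-methoxy-2-[3-methoxy-5-(3-methylbut-2-enyl)-6-(triisopropylsilyloxy)-1-benzofuran-2-yl]phenoxy}silane
Conditions: Pd(OAc)2 (cat.), 1,3-bis(diphenylphosphino)propane, HCO2H, Et3N, DMF, 70 °C
Reagents that add atoms: none
Why: Palladium-catalysed hydrodetriflation: zerovalent palladium inserts into the C4–O bond, formate replaces triflate and loses CO2 to give an aryl palladium hydride, and reductive elimination forms C4–H; no H2 or heterogeneous catalyst is present, so the prenyl alkene should survive.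

Step 9
Reactants: 21 triisopropyl{5-methoxy-2-[3-methoxy-5-(3-methylbut-2-enyl)-6-(triisopropylsilyloxy)-1-benzofuran-2-yl]phenoxy}silane
Product: 22 2-(2-hydroxy-4-methoxyphenyl)-3-methoxy-5-(3-methylbut-2-enyl)-1-benzofuran-6-ol
Conditions: Bu4NF, AcOH, THF, 0 °C
Reagents that add atoms: none
Why: Fluoride cleaves both aryl O–Si bonds; acetic acid protonates the phenoxides as they form, limiting air oxidation of the electron-rich product, and is far too weak to cyclise the prenyl group onto O6.

## Compound list

1 | 2-bromo-5-methoxyphenol | COc1ccc(Br)c(O)c1 | starting material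
2 | (2-bromo-5-methoxyphenoxy)triisopropylsilane | COc1ccc(Br)c(O[Si](C(C)C)(C(C)C)C(C)C)c1 | intermediate
3 | 3-methoxyfuran | COc1ccoc1 | starting material
4 | (3-methoxyfuran-2-yl)lithium (in-flask species) | [Li]c1occc1OC | intermediate
5 | chloro(3-methoxyfuran-2-yl)zinc (in-flask species) | Cl[Zn]c1occc1OC | intermediate
6 | triisopropyl[5-methoxy-2-(3-methoxyfuran-2-yl)phenoxy]silane | COc1ccc(-c2occc2OC)c(O[Si](C(C)C)(C(C)C)C(C)C)c1 | intermediate
7 | {4-methoxy-5-[4-methoxy-2-(triisopropylsilyloxy)phenyl]furan-2-yl}lithium (in-flask species) | [Li]c1cc(OC)c(-c2ccc(OC)cc2O[Si](C(C)C)(C(C)C)C(C)C)o1 | intermediate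
8 | 1-{4-methoxy-5-[4-methoxy-2-(triisopropylsilyloxy)phenyl]furan-2-yl}ethanone | CC(=O)c1cc(OC)c(-c2ccc(OC)cc2O[Si](C(C)C)(C(C)C)C(C)C)o1 | intermediate
9 | 4,4,4-trifluoro-1-{4-methoxy-5-[4-methoxy-2-(triisopropylsilyloxy)phenyl]furan-2-yl}butane-1,3-dione (crude, used directly) | O=C(CC(=O)C(F)(F)F)c1cc(OC)c(-c2ccc(OC)cc2O[Si](C(C)C)(C(C)C)C(C)C)o1 | intermediate
10 | 2-diazo-1-{4-methoxy-5-[4-methoxy-2-(triisopropylsilyloxy)phenyl]furan-2-yl}ethanone | [N-]=[N+]=CC(=O)c1cc(OC)c(-c2ccc(OC)cc2O[Si](C(C)C)(C(C)C)C(C)C)o1 | intermediate
11 | ethyl 4-methylpent-3-enoate | CCOC(=O)CC=C(C)C | starting material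
12 | lithium 1,1-dibromo-5-methylhexa-1,4-dien-2-olate (in-flask species) | [Li]OC(CC=C(C)C)=C(Br)Br | intermediate
13 | lithium 5-methylhex-4-en-1-yn-1-olate (in-flask species) | [Li]OC#CCC=C(C)C | intermediate
14 | triisopropyl(5-methylhex-4-en-1-ynyloxy)silane | CC(C)=CCC#CO[Si](C(C)C)(C(C)C)C(C)C | intermediate
15 | 2-{4-methoxy-5-[4-methoxy-2-(triisopropylsilyloxy)phenyl]furan-2-yl}ethenone (in-flask species) | O=C=Cc1cc(OC)c(-c2ccc(OC)cc2O[Si](C(C)C)(C(C)C)C(C)C)o1 | intermediate
16 | 4-{4-methoxy-5-[4-methoxy-2-(triisopropylsilyloxy)phenyl]furan-2-yl}-2-(3-methylbut-2-enyl)-3-(triisopropylsilyloxy)cyclobut-2-en-1-one (racemic, in-flask species) | O=C1C(CC=C(C)C)=C(O[Si](C(C)C)(C(C)C)C(C)C)C1c1cc(OC)c(-c2ccc(OC)cc2O[Si](C(C)C)(C(C)C)C(C)C)o1 | intermediate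
17 | (3E)-4-{4-methoxy-5-[4-methoxy-2-(triisopropylsilyloxy)phenyl]furan-2-yl}-2-(3-methylbut-2-enyl)-3-(triisopropylsilyloxy)buta-1,3-dien-1-one (in-flask species) | O=C=C(CC=C(C)C)/C(O[Si](C(C)C)(C(C)C)C(C)C)=C\c1cc(OC)c(-c2ccc(OC)cc2O[Si](C(C)C)(C(C)C)C(C)C)o1 | intermediate
18 | 3-methoxy-2-[4-methoxy-2-(triisopropylsilyloxy)phenyl]-5-(3-methylbut-2-enyl)-6-(triisopropylsilyloxy)-3aH-1-benzofuran-4-one (racemic, in-flask species) | O=C1C(CC=C(C)C)=C(O[Si](C(C)C)(C(C)C)C(C)C)C=C2OC(-c3ccc(OC)cc3O[Si](C(C)C)(C(C)C)C(C)C)=C(OC)C12 | intermediate
19 | 3-methoxy-2-[4-methoxy-2-(triisopropylsilyloxy)phenyl]-5-(3-methylbut-2-enyl)-6-(triisopropylsilyloxy)-1-benzofuran-4-ol | COc1ccc(-c2oc3cc(O[Si](C(C)C)(C(C)C)C(C)C)c(CC=C(C)C)c(O)c3c2OC)c(O[Si](C(C)C)(C(C)C)C(C)C)c1 | intermediate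
20 | 3-methoxy-2-[4-methoxy-2-(triisopropylsilyloxy)phenyl]-5-(3-methylbut-2-enyl)-6-(triisopropylsilyloxy)-1-benzofuran-4-yl trifluoromethanesulfonate | COc1ccc(-c2oc3cc(O[Si](C(C)C)(C(C)C)C(C)C)c(CC=C(C)C)c(OS(=O)(=O)C(F)(F)F)c3c2OC)c(O[Si](C(C)C)(C(C)C)C(C)C)c1 | intermediate
21 | triisopropyl{5-methoxy-2-[3-methoxy-5-(3-methylbut-2-enyl)-6-(triisopropylsilyloxy)-1-benzofuran-2-yl]phenoxy}silane | COc1ccc(-c2oc3cc(O[Si](C(C)C)(C(C)C)C(C)C)c(CC=C(C)C)cc3c2OC)c(O[Si](C(C)C)(C(C)C)C(C)C)c1 | intermediate
22 | 2-(2-hydroxy-4-methoxyphenyl)-3-methoxy-5-(3-methylbut-2-enyl)-1-benzofuran-6-ol | COc1ccc(-c2oc3cc(O)c(CC=C(C)C)cc3c2OC)c(O)c1 | target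

## Step count and least certain steps

Total: 9 steps. Longest linear sequence: 8 steps (1 → 2 → 6 → 8 → 10 → 19 → 20 → 21 → 22, steps 1, 2, 3, 4, 6, 7, 8 and 9); the alkyne branch (step 5) joins at step 6.

**Step 6 (key step).** The product is a strongly absorbing 2-arylbenzofuran, so screening of the light and secondary photochemistry of the product may slow or erode the reaction. The new C4 phenol may also be acylated by unreacted ketene, and thermal conversion of the cyclobutenone may be incomplete. Fallback: generate the same ketene without light. The fallback sets out from 10: silver-catalysed Wolff rearrangement in wet solvent (PhCO2Ag cat., Et3N, THF–H2O, dark) should give {4-methoxy-5-[4-methoxy-2-(triisopropylsilyloxy)phenyl]furan-2-yl}acetic acid F1 (Arndt–Eistert homologation). Neutral chlorination with 1-chloro-N,N,2-trimethylprop-1-en-1-amine in CH2Cl2 should give {4-methoxy-5-[4-methoxy-2-(triisopropylsilyloxy)phenyl]furan-2-yl}acetyl chloride F2. Slow addition of Et3N to F2 and 14 in toluene, then heating to 80–110 °C, should give the ketene by dehydrochlorination and carry it through the same cycloaddition, opening and closure. The fallback comes back to the route at 19.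

**Step 5.** The methylene group of 11 is both allylic and α to the ester, so proton transfer to the carbenoid or amide base may compete with carbonyl addition and the alkene may drift into conjugation; silylation on carbon may compete with silylation on oxygen. Fallback: build the alkyne first and oxidise it. The fallback sets out from 11: reduction with i-Bu2AlH (CH2Cl2, −78 °C) should give 4-methylpent-3-enal F3, and Corey–Fuchs olefination (CBr4, PPh3, CH2Cl2, 0 °C, non-basic) should give 1,1-dibromo-5-methylhexa-1,4-diene F4. Two equivalents of n-BuLi (THF, −78 °C) should convert F4 into (5-methylhex-4-en-1-ynyl)lithium F5. Oxidation of F5 with lithium tert-butyl peroxide (from t-BuOOH and LiN(SiMe3)2, −78 → 0 °C) should give the ynolate 13, which is silylated as in step 5. The fallback comes back to the route at 14.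

**Step 3.** Metalation may occur in part at the aryl carbon between the two ring B oxygens or at the furan β-position, and the furyllithium may be quenched by proton transfer from the acetamide instead of adding to it. Fallback: electrophilic substitution in place of metalation. The fallback sets out from 6: Vilsmeier–Haack formylation (POCl3, DMF, 0 °C → rt; buffered aqueous NaOAc work-up) at the free furan α-position should give 4-methoxy-5-[4-methoxy-2-(triisopropylsilyloxy)phenyl]furan-2-carbaldehyde F6. Addition of MeMgBr (THF, −78 °C) should give 1-{4-methoxy-5-[4-methoxy-2-(triisopropylsilyloxy)phenyl]furan-2-yl}ethanol F7, and oxidation with MnO2 (CH2Cl2, rt) comes back to the route at 8.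

**Step 8.** Oxidative addition into a C–O bond flanked on both sides may be slow, so that S–O cleavage back to the phenol, or palladium hydride migration along the prenyl chain, competes. Fallback: change both the leaving group and the metal. The fallback sets out from 19: MsCl and Et3N (CH2Cl2, 0 °C) should give 3-methoxy-2-[4-methoxy-2-(triisopropylsilyloxy)phenyl]-5-(3-methylbut-2-enyl)-6-(triisopropylsilyloxy)-1-benzofuran-4-yl methanesulfonate F8, which resists S–O cleavage. Nickel-catalysed hydrogenolysis of the aryl sulfonate (NiCl2(PPh3)2, PPh3, Zn, MeOH, DMF, 60–70 °C; zerovalent nickel inserts more readily into hindered aryl C–O bonds) comes back to the route at 21.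

## Further compounds

F1 | step 6 | {4-methoxy-5-[4-methoxy-2-(triisopropylsilyloxy)phenyl]furan-2-yl}acetic acid | OC(=O)Cc1cc(OC)c(-c2ccc(OC)cc2O[Si](C(C)C)(C(C)C)C(C)C)o1
F2 | step 6 | {4-methoxy-5-[4-methoxy-2-(triisopropylsilyloxy)phenyl]furan-2-yl}acetyl chloride | ClC(=O)Cc1cc(OC)c(-c2ccc(OC)cc2O[Si](C(C)C)(C(C)C)C(C)C)o1
F3 | step 5 | 4-methylpent-3-enal | CC(C)=CCC=O
F4 | step 5 | 1,1-dibromo-5-methylhexa-1,4-diene | CC(C)=CCC=C(Br)Br
F5 | step 5 | (5-methylhex-4-en-1-ynyl)lithium | [Li]C#CCC=C(C)C
F6 | step 3 | 4-methoxy-5-[4-methoxy-2-(triisopropylsilyloxy)phenyl]furan-2-carbaldehyde | O=Cc1cc(OC)c(-c2ccc(OC)cc2O[Si](C(C)C)(C(C)C)C(C)C)o1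
F7 | step 3 | 1-{4-methoxy-5-[4-methoxy-2-(triisopropylsilyloxy)phenyl]furan-2-yl}ethanol (racemic) | CC(O)c1cc(OC)c(-c2ccc(OC)cc2O[Si](C(C)C)(C(C)C)C(C)C)o1
F8 | step 8 | 3-methoxy-2-[4-methoxy-2-(triisopropylsilyloxy)phenyl]-5-(3-methylbut-2-enyl)-6-(triisopropylsilyloxy)-1-benzofuran-4-yl methanesulfonate | COc1ccc(-c2oc3cc(O[Si](C(C)C)(C(C)C)C(C)C)c(CC=C(C)C)c(OS(C)(=O)=O)c3c2OC)c(O[Si](C(C)C)(C(C)C)C(C)C)c1
A1 | alternative 1 | 3-methoxy-6-(methoxymethoxy)-5-(3-methylbut-2-enyl)-1-benzofuran-2-carboxylic acid | COc1c(C(=O)O)oc2cc(OCOC)c(CC=C(C)C)cc12
A2 | alternative 1 | 3-bromo-4-methoxy-7-(methoxymethoxy)-6-(3-methylbut-2-enyl)chromen-2-one | COc1c(Br)c(=O)oc2cc(OCOC)c(CC=C(C)C)cc12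
A3 | alternative 2 | bis(tert-butyldimethylsilyl) ether of the target | COc1ccc(-c2oc3cc(O[Si](C)(C)C(C)(C)C)c(CC=C(C)C)cc3c2OC)c(O[Si](C)(C)C(C)(C)C)c1
A4 | alternative 2 | {[2-({2-[tert-butyl(dimethyl)silyloxy]-4-methoxybenzoyl}oxy)-4-[tert-butyl(dimethyl)silyloxy]-5-(3-methylbut-2-enyl)phenyl](methoxy)methyl}triphenylphosphonium bromide (racemic) | COC(c1cc(CC=C(C)C)c(O[Si](C)(C)C(C)(C)C)cc1OC(=O)c1ccc(OC)cc1O[Si](C)(C)C(C)(C)C)[P+](c1ccccc1)(c1ccccc1)c1ccccc1.[Br-]
A5 | alternative 3 | 6-O-triisopropylsilyl ether of the target | COc1ccc(-c2oc3cc(O[Si](C(C)C)(C(C)C)C(C)C)c(CC=C(C)C)cc3c2OC)c(O)c1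
A6 | alternative 3 | (3E)-1-diazo-4-[3-methoxy-5-(3-methylbut-2-enyl)-6-(triisopropylsilyloxy)-1-benzofuran-2-yl]but-3-en-2-one | [N-]=[N+]=CC(=O)/C=C/c1oc2cc(O[Si](C(C)C)(C(C)C)C(C)C)c(CC=C(C)C)cc2c1OC
A7 | alternative 3 | methoxyethyne | COC#C
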